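## Structural features

The target is a single ten-membered carbocycle, a cis,cis-germacradiene, esterified through the oxygen on one ring carbon with 4-hydroxy-3-methoxybenzoic (vanillic) acid. The ring is numbered C1=C10(CH3)–C9H2–C8(O-vanilloyl)–C7(isopropyl)–C6(OH)–C5=C4(CH3)–C3H2–C2H2, and this skeletal numbering is used for every intermediate. Both ring alkenes are trisubstituted and Z, and C10=C1–C2–C3–C4=C5 is a Z,Z-1,5-diene. The three stereocentres are contiguous, C6 (R), C7 (S) and C8 (R): the two oxygens are 1,3-anti, and with the ring drawn flat the isopropyl group is cis to the ester oxygen and trans to the hydroxyl. Fragile points are the secondary allylic alcohol at C6 (ionisation, transannular attack), the 1,3-diol monoester (acyl migration from O8 to O6), the β-hydroxy ketone that precedes it (retro-aldol ring opening, dehydration, epimerisation at C7), the acid-sensitive medium-ring diene and the free phenol. The real difficulty is to close a ten-membered ring, keep two trisubstituted alkenes Z, and place two differentiated oxygens and an isopropyl group on three adjacent ring carbons in one absolute configuration. The key step exploits that the segment C9–C10(CH3)=C1–C2–C3–C4(CH3)=C5–C6 is the whole carbon framework of 1,5-dimethylcycloocta-1,5-diene, alkene geometry included, so the target ring is that eight-membered ring with the unit C7–C8 inserted between C6 and C9. Because C7 carries the isopropyl group and C6 the oxygen, the inserted unit can arrive as a 3-methylbut-1-en-2-yl group on a C6 carbinol, and the enlargement leaves a C6 ketone from which C8, C7 and C6 are addressed in turn.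

## Logic of the disconnections

22 ⇒ 21. Only the O–Si bond on the phenol oxygen is cut. The phenol must be masked because its acidic proton would quench the samarium alkoxide catalyst one step earlier. The forward step must remove silicon without moving the acyl group from O8 to O6.

21 ⇒ 18 + 20. The acyl C–O8 bond and the C6–H bond are cut together (Tishchenko retron of a 1,3-anti diol monoester). This removes the C6 stereocentre and the question of which hydroxyl is esterified, and makes the aryl part a simple aldehyde. The forward step must deliver hydride to C6 cis to C8–O inside a ten-membered ring, without retro-aldol opening of 18 and without later acyl migration.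

20 ⇒ 19. The O–Si bond is cut; 19 is commercial.

18 ⇒ 16. The C8–O bond and the C7–H bond are cut (conjugate-addition retron). This removes both remaining stereocentres and leaves an achiral trienone, so absolute configuration can come from a catalyst. The forward step must choose C8 over the fully substituted C4, choose one enone face, and protonate C7 on the correct face.

16 ⇒ 13. The C7=C8 unsaturation is removed. 13 is the direct product of the ring enlargement and has a single sp3 α-carbon (C7). The forward step must enolise toward C7 and eliminate into the ring, not toward the isopropyl methine.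

13 ⇒ 10 (key disconnection). The C8–C9 bond is cut and C9 is reconnected to C6. The ten-membered ring becomes an eight-membered one, both Z alkenes become those of a strain-free cyclooctadiene, and the isopropyl-bearing two-carbon unit becomes an alkenyl substituent. The forward step must let C9 migrate from C6 to C8 (1,3-shift) faster than the 3,3-shift, closure onto C4, or proton transfer.

10 ⇒ 6 + 7. The C6–C7 bond is cut (carbinol to alkenyl metal). The forward step must be a clean 1,2-addition to an enone whose C9 methylene is doubly activated, so a non-basic organometallic is needed.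

6 ⇒ 5. The C6 carbonyl and C5=C4 are traced back to a tertiary C4 carbinol with a C5=C6 alkene (1,3-oxygen transposition). This returns the oxygen to the methyl-bearing carbon, where the starting diene can accept it. The forward oxidation must tolerate the second alkene and must not conjugate it.

5 ⇒ 2 ⇒ 1. The C4–O bond and the C5=C6 alkene come from an epoxide across C4=C5, opened at C5 by selenium and eliminated toward C6; the epoxide comes from one of the two equivalent alkenes of 1. The forward steps require mono-oxidation of a symmetric diene and an SN2 opening of a medium-ring epoxide.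

## Other disconnections considered

Alternative 1: The cut is the C2–C3 single bond of the ethano bridge.

- **Forward step:** the open-chain allylic sulfone A1 (phenylsulfonyl on C2, primary allylic chloride on C3, O8 as 4-methoxybenzyl ether, O6 as silyl ether) is deprotonated at C2 under high dilution (KN(SiMe3)2, THF). The carbanion displaces chloride to give the ring sulfone A2.
- **In favour:** sulfur-stabilised allyl anion alkylation is an established way to close ten-membered rings. All three stereocentres and both Z alkenes are made and checked in an open chain by reliable aldol and olefination chemistry. The two oxygens are differentiated from the start.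
- **Against:** the closure pays the full entropic and strain cost of a ten-membered ring (high dilution, oligomers). The allyl anion can alkylate at its γ-terminus and the chloride can react in SN2′ fashion. Reductive desulfonylation of A2 (Na(Hg) or a palladium hydride method) may shift or isomerise C1=C10. Removing the benzyl-type ether, esterifying and desilylating add further steps. A1 itself would need well over fifteen linear steps.
- **Comparison:** on stereocontrol and oxygen differentiation this plan is better than the chosen one, which relies on a catalytic borylation of an unusual medium-ring enone and on a protonation for C7. Its ring-closing mechanism (plain SN2) is also more predictable than an ion-pair 1,3-shift. On alkene geometry the two are equal in outcome, but the chosen plan inherits both Z alkenes from a commodity diene instead of building them. On step economy the chosen plan is far shorter.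

Alternative 2: The cut is the C6–C7 bond, read as the bond made in a [2,3]-Wittig shift.

- **Forward step:** the thirteen-membered cyclic diallyl ether A3 (C6H2–O–C12H2–C11(CH3)=C7, drawn with an E C11=C7 bond, O8 as triethylsilyl ether) is lithiated at C6 (n-BuLi, THF, −78 °C). The α-oxy carbanion bonds to C7 as O–C12 breaks, and the ring contracts to A4, which carries a free C6–OH and an isopropenyl group on C7.
- **In favour:** the hard ring is reached from an easier thirteen-membered etherification. C6 and C7 are created together in one concerted suprafacial C–C bond formation. O6 emerges free while O8 stays protected.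
- **Against:** both ether α-carbons are allylic (C6 next to C5=C4, C12 next to C11=C7), so nothing in A3 secures lithiation at C6; lithiation at C12 would lead to a shift onto C4 or to a [1,2]-shift. The relative configuration of C6 and C7 to C8 depends on the folding of a thirteen-membered transition state and on the C11=C7 geometry, and is hard to predict. The isopropenyl group of A4 must then be hydrogenated in the presence of two trisubstituted alkenes (plausible with RhCl(PPh3)3, but an extra step). C8 and both Z alkenes must still come from a long acyclic synthesis.
- **Comparison:** for C7 this plan is better than the chosen one (C–C bond formation rather than protonation). For oxygen differentiation it is equal (the chosen plan gets this from the Tishchenko step). Mechanistically the sigmatropic step carries stereochemical information, whereas the chosen key step creates none. On regiochemical security of the key step and on step economy the chosen plan is ahead.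

Alternative 3: The ring is hidden in a bicycle: a transannular C4–C8 bond is added in retrosynthesis.

- **Forward step:** the cis-fused bicyclo[5.3.0]decene A5 (tertiary C8–OH at the ring fusion, angular methyl on C4, mesylate on C5, silyl ether on C6, isopropyl on C7) is treated with base. The C8 alkoxide expels the C5 mesylate while C4–C8 breaks, giving the ten-membered silyloxy ketone A6 with a new C8 carbonyl and the C4=C5 alkene.
- **In favour:** the fragmentation is stereospecific, so the Z geometry of C4=C5 follows from the relative configuration of A5. Ring strain is paid by an irreversible step without high dilution. C6 and C7 can be set on a rigid bicycle.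
- **Against:** A5 has five stereocentres, two of them fully substituted, plus a Z trisubstituted alkene in its seven-membered ring; making it would take longer than the whole chosen route. The leaving group sits on the five-membered ring, where alignment with the fusion bond is only approximately antiperiplanar. A6 is a β-silyloxy ketone with an enolisable C7, formed under basic conditions, so loss of the C6 oxygen and epimerisation at C7 are real risks. The C8 ketone must then be reduced to the 8R alcohol by reagent control in a flexible ring before acylation.
- **Comparison:** for the C4=C5 geometry this plan is equal to the chosen one (both secure it, one by stereospecific fragmentation, the other by inheritance). Its key-step mechanism is better defined stereoelectronically than the 1,3-shift. On oxygen placement it is weaker, since the Tishchenko logic would put the ester on the wrong oxygen. On step economy it is much weaker.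

Key step: step 5

Remark on the chemistry (assumption 1): commercial dimethylcycloocta-1,5-diene is an isomer mixture; the route assumes the pure 1,5-dimethyl isomer 1 (fractionated), since the 1,6-isomer would give a regioisomeric dienone.

Remark on the chemistry (assumption 2): the facial sense of the copper catalyst on this medium-ring enone cannot be assigned beforehand; the QuinoxP* enantiomer that sets C8 (R) is chosen by trial.

Remark on descriptors: C7 is S in 17, 21 and 22 and R in 18 with unchanged geometry, because the priorities of its neighbours change.

## Route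

Step 1
Reactants: 1 (1Z,5Z)-1,5-dimethylcycloocta-1,5-diene
Product: 2 rac-(1R,8S,4Z)-1,5-dimethyl-9-oxabicyclo[6.1.0]non-4-ene
Conditions: mCPBA (0.9 equiv), NaHCO3, CH2Cl2, 0 °C
Reagents that add atoms: 3-chloroperoxybenzoic acid (mCPBA), SMILES OOC(=O)c1cccc(Cl)c1
Why: Prilezhaev epoxidation; the two trisubstituted alkenes of 1 are equivalent, so mono-epoxidation can give only one racemic cis-epoxide, and a slight deficit of peracid limits bis-epoxidation (unreacted 1 is recycled).

Step 2
Reactants: 2 rac-(1R,8S,4Z)-1,5-dimethyl-9-oxabicyclo[6.1.0]non-4-ene
Product: 5 rac-(2Z,5Z)-1,5-dimethylcycloocta-2,5-dien-1-ol, via trans-hydroxy selenide 3 (not isolated), via selenoxide 4 (not isolated)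
Conditions: PhSeSePh, NaBH4, EtOH, reflux; then THF, 30% H2O2, 0 °C to rt
Reagents that add atoms: none
Why: Sharpless–Lauer conversion of an epoxide into the transposed allylic alcohol: benzeneselenolate opens 2 by SN2 attack at the less substituted epoxide carbon, and the selenoxide can only eliminate syn toward the neighbouring ring CH2 because the carbinol carbon has no hydrogen; the single stereocentre of 5 is racemic and is erased in step 3.

Step 3
Reactants: 5 rac-(2Z,5Z)-1,5-dimethylcycloocta-2,5-dien-1-ol
Product: 6 (2Z,6Z)-3,7-dimethylcycloocta-2,6-dien-1-one
Conditions: C5H5NH[CrO3Cl] (2 equiv), 4 Å sieves, CH2Cl2, rt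
Reagents that add atoms: pyridinium chlorochromate C5H5NH[CrO3Cl], SMILES [O-][Cr](=O)(=O)Cl.c1cc[nH+]cc1 (supplies the carbonyl oxygen)
Why: Dauben oxidative 1,3-transposition: the chromate ester of the tertiary allylic alcohol undergoes a [3,3] shift to the secondary allylic chromate, which is oxidised by hexavalent chromium to the β-methyl enone; the new alkene is Z because it lies in an eight-membered ring.

Step 4
Reactants: 6 (2Z,6Z)-3,7-dimethylcycloocta-2,6-dien-1-one; 7 2-bromo-3-methylbut-1-ene
Product: 10 rac-(2Z,6Z)-3,7-dimethyl-1-(3-methylbut-1-en-2-yl)cycloocta-2,6-dien-1-ol, via alkenyllithium 8 (not isolated), via alkenylcerium dichloride 9 (not isolated)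
Conditions: 7, t-BuLi (2 equiv), Et2O, −78 °C; CeCl3 (anhydrous), THF, −78 °C; then 6, −78 °C; aq. NH4Cl
Reagents that add atoms: none
Why: Bromine–lithium exchange followed by Imamoto organocerium 1,2-addition; the weakly basic, oxophilic cerium reagent adds to the carbonyl of the β,β-disubstituted enone without enolising the doubly activated C9 methylene; the new tertiary stereocentre is racemic and is destroyed in step 5.

Step 5
Reactants: 10 rac-(2Z,6Z)-3,7-dimethyl-1-(3-methylbut-1-en-2-yl)cycloocta-2,6-dien-1-ol
Product: 13 rac-(2Z,6Z)-3,7-dimethyl-10-(propan-2-yl)cyclodeca-2,6-dien-1-one, via potassium alkoxide 11 (not isolated), via potassium enolate 12 (not isolated)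
Conditions: KH (1.5 equiv), 18-crown-6 (1.5 equiv), THF, 0 °C to rt; AcOH, −78 °C
Reagents that add atoms: none
Why: KH deprotonates the tertiary carbinol and 18-crown-6 frees the alkoxide, which weakens C6–C9, the only bond at the carbinol carbon whose heterolysis leaves a stabilised (allylic, C9–C10–C1) carbanion beside a cross-conjugated dienone (C5=C4–C6(=O)–C7=C8). Within the contact ion pair the C9 terminus, which starts next to C6, re-bonds to C8, the unsubstituted β-carbon of the isopropyl-bearing enone arm; this net 1,3-shift forms C8–C9 and the ten-membered enolate 12, which AcOH protonates to 13. The closest known reaction type is the oxyanion-accelerated two-carbon ring expansion (anionic 1,3-shift) of potassium 1-vinylcycloalk-3-en-1-olates; the closure is formally 10-endo-trig and is feasible because the nucleophile never leaves the vicinity of the acceptor. No stereocentre of the target is created: C6 becomes a carbonyl carbon, and C7 is protonated unselectively and stays epimerisable. Both Z alkenes are carried over from the eight-membered ring, C4=C5 as a spectator and C10=C1 because the allyl anion keeps its configuration at low temperature. The step needs the 1,3-shift to beat the 3,3-shift (C1 to C8, which would give an eight-membered ketone with an isopropenyl side chain), 6-exo closure of C9 onto C4, and proton transfer that would leave an open-chain enolate. The initial proximity of C9 to C8, the ring-locked Z geometry that holds C1 away from C8, the quaternary centre that attack at the fully substituted C4 would create, and the low temperature all favour the wanted channel.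

Step 6
Reactants: 13 rac-(2Z,6Z)-3,7-dimethyl-10-(propan-2-yl)cyclodeca-2,6-dien-1-one
Product: 16 (2Z,6Z,9Z)-3,7-dimethyl-10-(propan-2-yl)cyclodeca-2,6,9-trien-1-one, via lithium enolate 14 (not isolated), via trimethylsilyl enol ether 15 (not isolated)
Conditions: LiN(iPr)2, TMSCl, THF, −78 °C; then Pd(OAc)2 (1.1 equiv), MeCN, rt
Reagents that add atoms: none
Why: Kinetic deprotonation of the enone at its only sp3 α-carbon (C7, the α′ position, as with piperitone-type enones) and O-silylation give the cross-conjugated silyl dienol ether; Saegusa–Ito oxidation (C-palladation at C7 by divalent palladium, syn β-hydride elimination of a C8 hydrogen) gives the trienone, expected as the ring-cis (Z) C7=C8 isomer in a ring that already holds two Z alkenes; 16 is achiral.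

Step 7
Reactants: 16 (2Z,6Z,9Z)-3,7-dimethyl-10-(propan-2-yl)cyclodeca-2,6,9-trien-1-one
Product: 18 (2Z,6Z,9R,10R)-9-hydroxy-3,7-dimethyl-10-(propan-2-yl)cyclodeca-2,6-dien-1-one, via pinacol boronate 17 (not isolated)
Conditions: CuCl (5 mol%), 2,3-bis(tert-butylmethylphosphino)quinoxaline [QuinoxP*] (6 mol%, enantiomer chosen for (9R,10R)-18), NaOtBu (10 mol%), B2pin2 (1.2 equiv), MeOH (2 equiv), THF, 0 °C to rt; then NaBO3·4H2O, THF/H2O, rt
Reagents that add atoms: sodium perborate tetrahydrate NaBO3·4H2O, SMILES [Na+].[Na+].O[B-]1(O)OO[B-](O)(O)OO1 (dimeric anion, water of crystallisation omitted; supplies the C8 oxygen)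
Why: Copper-catalysed enantioselective conjugate borylation: the ligated copper boryl adds across C7=C8 with boron on the β-carbon C8 in preference to the fully substituted β-carbon C4, and the chiral diphosphine selects the enone face and so sets C8 (R). Methanol protonates the copper enolate at C7, expected on the face away from the bulky boryl group, which gives the 7,8-anti-aldol relationship of the target. Perborate then replaces boron by oxygen with retention without epoxidising the remaining enone.

Step 8
Reactants: 19 vanillin (4-hydroxy-3-methoxybenzaldehyde)
Product: 20 4-[(tert-butyldimethylsilyl)oxy]-3-methoxybenzaldehyde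
Conditions: TBSCl, imidazole, CH2Cl2, rt
Reagents that add atoms: tert-butyldimethylsilyl chloride (TBSCl), SMILES CC(C)(C)[Si](C)(C)Cl
Why: Standard silylation of a phenol; it masks the acidic OH that would otherwise quench the samarium alkoxide catalyst of step 9.

Step 9
Reactants: 18 (2Z,6Z,9R,10R)-9-hydroxy-3,7-dimethyl-10-(propan-2-yl)cyclodeca-2,6-dien-1-one; 20 4-[(tert-butyldimethylsilyl)oxy]-3-methoxybenzaldehyde
Product: 21 (1R,3Z,7Z,9R,10S)-9-hydroxy-3,7-dimethyl-10-(propan-2-yl)cyclodeca-3,7-dien-1-yl 4-[(tert-butyldimethylsilyl)oxy]-3-methoxybenzoate
Conditions: SmI2 (30 mol%) premixed with 20 (5 equiv), THF, −10 °C, dark; then 18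
Reagents that add atoms: none
Why: Evans–Tishchenko reduction: trivalent samarium (formed when SmI2 meets the aldehyde) binds the hemiacetal made from the C8 hydroxyl and 20 together with the C6 carbonyl, and the hemiacetal C–H is delivered as hydride to C6 through a chair-like six-membered transition state. The new C6–O bond is therefore 1,3-anti to C8–O (6R), and the acyl group ends on O8, which is the ester regiochemistry of the target.

Step 10
Reactants: 21 (1R,3Z,7Z,9R,10S)-9-hydroxy-3,7-dimethyl-10-(propan-2-yl)cyclodeca-3,7-dien-1-yl 4-[(tert-butyldimethylsilyl)oxy]-3-methoxybenzoate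
Product: 22 (1R,3Z,7Z,9R,10S)-9-hydroxy-3,7-dimethyl-10-(propan-2-yl)cyclodeca-3,7-dien-1-yl 4-hydroxy-3-methoxybenzoate
Conditions: Bu4NF, AcOH (1:1), THF, 0 °C
Reagents that add atoms: none
Why: Fluoride cleaves the aryl silyl ether far faster than it touches the ester; buffering with AcOH keeps the phenoxide from promoting O8 to O6 acyl migration; stereocentres and alkenes are untouched.

## Compound list

1 | (1Z,5Z)-1,5-dimethylcycloocta-1,5-diene | C1/C=C(C)\CC/C=C(C)\C1 | starting material
2 | rac-(1R,8S,4Z)-1,5-dimethyl-9-oxabicyclo[6.1.0]non-4-ene (cis-epoxide) | C[C@@]12CC/C=C(C)\CC[C@@H]1O2 | intermediate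
3 | rac-(1R,2R,5Z)-1,5-dimethyl-2-(phenylselanyl)cyclooct-5-en-1-ol (trans-hydroxy selenide) | C[C@@]1(O)CC/C=C(C)\CC[C@H]1[Se]c2ccccc2 | intermediate
4 | rac-(1R,2R,5Z)-2-(benzeneseleninyl)-1,5-dimethylcyclooct-5-en-1-ol (mixture at selenium) | C[C@@]1(O)CC/C=C(C)\CC[C@H]1[Se](=O)c2ccccc2 | intermediate
5 | rac-(2Z,5Z)-1,5-dimethylcycloocta-2,5-dien-1-ol | CC1(O)/C=C\C/C(C)=C\CC1 | intermediate
6 | (2Z,6Z)-3,7-dimethylcycloocta-2,6-dien-1-one | O=C1/C=C(C)\CC/C=C(C)\C1 | intermediate
7 | 2-bromo-3-methylbut-1-ene | C=C(Br)C(C)C | starting material
8 | (3-methylbut-1-en-2-yl)lithium | [Li]C(=C)C(C)C | intermediate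
9 | dichloro(3-methylbut-1-en-2-yl)cerium | Cl[Ce](Cl)C(=C)C(C)C | intermediate
10 | rac-(2Z,6Z)-3,7-dimethyl-1-(3-methylbut-1-en-2-yl)cycloocta-2,6-dien-1-ol | C1/C=C(C)\CC(O)(C(=C)C(C)C)/C=C(C)\C1 | intermediate
11 | potassium rac-(2Z,6Z)-3,7-dimethyl-1-(3-methylbut-1-en-2-yl)cycloocta-2,6-dien-1-olate | C1/C=C(C)\CC([O-])(C(=C)C(C)C)/C=C(C)\C1.[K+] | intermediate
12 | potassium (2Z,6Z)-3,7-dimethyl-10-(propan-2-yl)cyclodeca-1(10),2,6-trien-1-olate (enolate C=C geometry not specified) | CC(C)C1=C([O-])/C=C(C)\CC/C=C(C)\CC1.[K+] | intermediate
13 | rac-(2Z,6Z)-3,7-dimethyl-10-(propan-2-yl)cyclodeca-2,6-dien-1-one | O=C1/C=C(C)\CC/C=C(C)\CCC1C(C)C | intermediate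
14 | lithium (2Z,6Z)-3,7-dimethyl-10-(propan-2-yl)cyclodeca-1(10),2,6-trien-1-olate (enolate C=C geometry not specified) | CC(C)C1=C([O-])/C=C(C)\CC/C=C(C)\CC1.[Li+] | intermediate
15 | trimethyl{[(2Z,6Z)-3,7-dimethyl-10-(propan-2-yl)cyclodeca-1(10),2,6-trien-1-yl]oxy}silane (enol C=C geometry not specified) | CC(C)C1=C(O[Si](C)(C)C)/C=C(C)\CC/C=C(C)\CC1 | intermediate
16 | (2Z,6Z,9Z)-3,7-dimethyl-10-(propan-2-yl)cyclodeca-2,6,9-trien-1-one | CC(C)/C1=C/C/C(C)=C\CC/C(C)=C\C1=O | intermediate
17 | (2Z,6Z,9R,10S)-3,7-dimethyl-10-(propan-2-yl)-9-(4,4,5,5-tetramethyl-1,3,2-dioxaborolan-2-yl)cyclodeca-2,6-dien-1-one | CC1(C)OB(OC1(C)C)[C@@H]2C/C(C)=C\CC/C(C)=C\C(=O)[C@@H]2C(C)C | intermediate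
18 | (2Z,6Z,9R,10R)-9-hydroxy-3,7-dimethyl-10-(propan-2-yl)cyclodeca-2,6-dien-1-one | O[C@@H]1C/C(C)=C\CC/C(C)=C\C(=O)[C@@H]1C(C)C | intermediate
19 | vanillin (4-hydroxy-3-methoxybenzaldehyde) | COc1cc(C=O)ccc1O | starting material
20 | 4-[(tert-butyldimethylsilyl)oxy]-3-methoxybenzaldehyde | COc1cc(C=O)ccc1O[Si](C)(C)C(C)(C)C | intermediate
21 | (1R,3Z,7Z,9R,10S)-9-hydroxy-3,7-dimethyl-10-(propan-2-yl)cyclodeca-3,7-dien-1-yl 4-[(tert-butyldimethylsilyl)oxy]-3-methoxybenzoate | COc1cc(C(=O)O[C@@H]2C/C(C)=C\CC/C(C)=C\[C@@H](O)[C@@H]2C(C)C)ccc1O[Si](C)(C)C(C)(C)C | intermediate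
22 | (1R,3Z,7Z,9R,10S)-9-hydroxy-3,7-dimethyl-10-(propan-2-yl)cyclodeca-3,7-dien-1-yl 4-hydroxy-3-methoxybenzoate | COc1cc(C(=O)O[C@@H]2C/C(C)=C\CC/C(C)=C\[C@@H](O)[C@@H]2C(C)C)ccc1O | target

## Step count and least certain steps

Total: 10 steps. Longest linear sequence: 9 steps (steps 1 to 7, 9 and 10, from 1); step 8 is a one-step side branch.

**Step 5 (key step).** The most likely failures are loss of pathway selectivity and loss of the ring. The allyl terminus C1 may bond to C8 (3,3-shift) instead of C9. If the carbanion escapes the ion pair, C9 may close onto C4 in a 6-exo mode. The allyl anion may also pick up a γ-proton of the dienone (C3–H or the C4 methyl), which would leave an open-chain enolate that cannot re-close. Fallback, setting out from 10 and coming back at 15: 10 is silylated with N-(trimethylsilyl)imidazole to the trimethylsilyl ether trimethyl{[(2Z,6Z)-3,7-dimethyl-1-(3-methylbut-1-en-2-yl)cycloocta-2,6-dien-1-yl]oxy}silane F1. F1 is passed in dilute solution through a hot tube (about 280–320 °C, short contact time). The neutral thermal siloxy 1,3-shift, known for 1-silyloxy-1-vinylcycloalk-3-enes, breaks the same C6–C9 bond homolytically and recombines at C8, with no carbanion to be protonated or to add to C4. It should give silyl enol ether 15 directly, which is oxidised with Pd(OAc)2 as in the second half of step 6. Contact time must be short enough that the Z,Z-1,5-diene of the product does not undergo Cope rearrangement.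

**Step 7.** Three things may go wrong: poor facial selectivity at C8, because a twisted, α-branched medium-ring Z-enone is an unusual substrate for the catalyst; protonation of the enolate at C7 from the wrong face, or later epimerisation there; and retro-aldol opening or dehydration of 18 during oxidation. Fallback, setting out from 16 and coming back at 18: nucleophilic asymmetric epoxidation (La(OiPr)3, BINOL of the appropriate sense, Ph3As=O, tert-butyl hydroperoxide, 4 Å sieves, THF) should attack the more accessible C7=C8 enone and give the epoxy ketone (1R,3Z,7Z,10R)-4,8-dimethyl-1-(propan-2-yl)-11-oxabicyclo[8.1.0]undeca-3,7-dien-2-one F2. SmI2 in THF/MeOH at −90 °C then cleaves the C7–O bond reductively and leaves the C8–O bond, giving 18 with C7 set by low-temperature protonation of a chelated samarium enolate.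

**Step 6.** β-Hydride elimination may run toward the isopropyl methine (exocyclic isopropylidene enone) instead of C8. Deprotonation of 13 may occur at a γ-position instead of C7. Divalent palladium may be held by the 1,5-diene and trigger transannular chemistry. The new alkene may form as a mixture of ring-cis and ring-trans isomers. Fallback, setting out from 12 (in the flask of step 5, before AcOH is added) and coming back at 16: the regiodefined potassium enolate is trapped with PhSeBr at −78 °C to give rac-(2Z,6Z)-3,7-dimethyl-10-(phenylselanyl)-10-(propan-2-yl)cyclodeca-2,6-dien-1-one F3. Oxidation (H2O2, pyridine, CH2Cl2, 0 °C) gives the selenoxide rac-(2Z,6Z)-10-(benzeneseleninyl)-3,7-dimethyl-10-(propan-2-yl)cyclodeca-2,6-dien-1-one F4, whose syn-elimination should prefer the ring C8 hydrogens over the hindered methine and gives 16 without any palladium.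

**Step 9.** Hemiacetal formation with the electron-rich aldehyde may be slow, giving the samarium alkoxide time to open 18 by retro-aldol. The product may suffer O8 to O6 acyl migration under the catalyst. The ring may distort the chair transition state and erode the 1,3-anti selectivity. Fallback, setting out from 18 and coming back at 21: hydroxyl-directed reduction with Me4NBH(OAc)3 in MeCN/AcOH at −30 °C (internal hydride delivery, 1,3-anti) gives (1R,2R,3R,4Z,8Z)-5,9-dimethyl-2-(propan-2-yl)cyclodeca-4,8-diene-1,3-diol F5. Aldehyde 20 is oxidised (NaClO2, NaH2PO4, 2-methylbut-2-ene, t-BuOH/H2O) to 4-[(tert-butyldimethylsilyl)oxy]-3-methoxybenzoic acid F6. F5 is esterified with one equivalent of F6 (N,N'-dicyclohexylcarbodiimide, 4-(dimethylamino)pyridine, CH2Cl2, low temperature), relying on the lower hindrance of the non-allylic C8 hydroxyl, to give 21.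

**Step 2.** SN2 opening of a cyclooctene oxide is slow because transannular hydrogens shield the backside, so incomplete conversion or transannular participation of the second alkene is possible. Fallback, setting out from 1 and coming back at 3: direct hydroxyselenation of 1 with N-(phenylselanyl)phthalimide, water and catalytic camphorsulfonic acid in CH2Cl2 (one equivalent) adds selenium and hydroxyl anti across one alkene with the hydroxyl on the methyl-bearing carbon. This is the same trans-hydroxy selenide 3, reached without the epoxide, and it is oxidised and eliminated to 5 as in step 2.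

Further compounds

F1 | step 5 | trimethyl{[(2Z,6Z)-3,7-dimethyl-1-(3-methylbut-1-en-2-yl)cycloocta-2,6-dien-1-yl]oxy}silane (racemic) | C1/C=C(C)\CC(O[Si](C)(C)C)(C(=C)C(C)C)/C=C(C)\C1
F2 | step 7 | (1R,3Z,7Z,10R)-4,8-dimethyl-1-(propan-2-yl)-11-oxabicyclo[8.1.0]undeca-3,7-dien-2-one | CC(C)[C@@]12O[C@@H]1C/C(C)=C\CC/C(C)=C\C2=O
F3 | step 6 | rac-(2Z,6Z)-3,7-dimethyl-10-(phenylselanyl)-10-(propan-2-yl)cyclodeca-2,6-dien-1-one | O=C1/C=C(C)\CC/C=C(C)\CCC1(C(C)C)[Se]c2ccccc2
F4 | step 6 | rac-(2Z,6Z)-10-(benzeneseleninyl)-3,7-dimethyl-10-(propan-2-yl)cyclodeca-2,6-dien-1-one | O=C1/C=C(C)\CC/C=C(C)\CCC1(C(C)C)[Se](=O)c2ccccc2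
F5 | step 9 | (1R,2R,3R,4Z,8Z)-5,9-dimethyl-2-(propan-2-yl)cyclodeca-4,8-diene-1,3-diol | O[C@@H]1C/C(C)=C\CC/C(C)=C\[C@@H](O)[C@@H]1C(C)C
F6 | step 9 | 4-[(tert-butyldimethylsilyl)oxy]-3-methoxybenzoic acid | COc1cc(C(=O)O)ccc1O[Si](C)(C)C(C)(C)C
F0 | step 2 | none | none
A1 | alternative 1 | open-chain (2Z,8Z)-10-chloro-3,9-dimethyl-5-[(4-methoxyphenyl)methoxy]-6-(propan-2-yl)-7-[(tert-butyldimethylsilyl)oxy]deca-2,8-dien-1-yl phenyl sulfone (chain C5, C6, C7 are skeletal C8, C7, C6, configured as in the target) | O=S(=O)(c1ccccc1)C/C=C(C)\C[C@@H](OCc2ccc(OC)cc2)[C@@H](C(C)C)[C@H](O[Si](C)(C)C(C)(C)C)/C=C(C)\CCl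
A2 | alternative 1 | 2-(benzenesulfonyl) Z,Z-cyclodecadiene with 8-O-(4-methoxybenzyl), 7-isopropyl and 6-O-(tert-butyldimethylsilyl) (skeletal numbering) | O=S(=O)(c1ccccc1)C1/C=C(C)\C[C@@H](OCc2ccc(OC)cc2)[C@@H](C(C)C)[C@H](O[Si](C)(C)C(C)(C)C)/C=C(C)\C1
A3 | alternative 2 | thirteen-membered cyclic diallyl ether C6H2–O–C12H2–C11(CH3)=C7 (E), with 8-O-triethylsilyl and the two Z ring alkenes (skeletal numbering) | CC[Si](CC)(CC)O[C@@H]1C/C(C)=C\CC/C(C)=C\COC/C(C)=C/1
A4 | alternative 2 | 8-O-triethylsilyl 7-isopropenyl Z,Z-cyclodecadiene-6,8-diol (skeletal numbering) | CC[Si](CC)(CC)O[C@@H]1C/C(C)=C\CC/C(C)=C\[C@@H](O)[C@@H]1C(C)=C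
A5 | alternative 3 | cis-fused bicyclo[5.3.0]dec-ene with tertiary C8–OH at the ring fusion, angular C4 methyl, C5 mesylate cis to the seven-membered ring, C6 O-(tert-butyldimethylsilyl) and C7 isopropyl (skeletal numbering) | O[C@]12C/C(C)=C\CC[C@@]1(C)[C@@H](OS(C)(=O)=O)[C@@H](O[Si](C)(C)C(C)(C)C)[C@@H]2C(C)C
A6 | alternative 3 | 6-O-(tert-butyldimethylsilyl) 7-isopropyl Z,Z-cyclodecadien-8-one (skeletal numbering) | O=C1C/C(C)=C\CC/C(C)=C\[C@@H](O[Si](C)(C)C(C)(C)C)[C@@H]1C(C)C
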